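**Plan**

1. Numbering: C1–C10 is the ten-membered carbocycle (C1 CH2, C2 =CH, C3 enol-ether carbon, C4 C(CH3)OH, C5 CH2, C6 CHOAc, C7/C8 butenolide β/γ carbons, C9 =CH, C10 C(CH3)O); C11, C12, C13 are the lactone α-carbon, C=O and CH2OAc. The enabling feature: C3 (ketone level) and the enol-lactone carbon C8 lie 1,6 across this ring beside quaternary C10, the imprint of a [3,3] shift in a 1-vinyl-2-alkenylcyclohexan-1-ol.
2. Retrosynthesis: (a) C2=C3 enol ether → C3 hemiketal → C3 ketone and free C10–O; (b) C13–OAc/C7=C11 → α-methylene lactone with the C10 oxygen still bound to C7 (SN2′ retron), C6–OAc → epimeric C6–OH; (c) cut C1–C10 and restore C3–C8 (oxy-Cope retron).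
3. The cyclohexanol is then stripped of the C3 vinyl group, the C7–O–C10 dihydrofuran (C8 allyl → methyl ketone), C13 (Mannich), C11–C12 (acetate aldol on a C7 ketone), the C8 allyl group and the C6 oxygen, back to the cis-dihydrodiol of toluene.
4. Forward ring order: cyclohexane C3–C8 (from toluene) → cis-fused γ-lactone (step 12) → dihydrofuran, completing a propellane on C7–C8 (step 16) → ten-membered ring by ring expansion (step 18) → butenolide and C3–O–C10 bridge (steps 19, 22).
5. Design point: C7 stays sp3 and bound to the C10 oxygen until after the rearrangement. A planar butenolide would hold O–C8 equatorial and the alkenyl group axial, and a chair shift from that conformer gives the other C8=C9 isomer. The tether also fixes the position and Z geometry of the enol ether.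
6. Stereochemistry: the enzymatic diol gives the absolute configuration; its acetonide steers C4 (singlet oxygen, anti), C8 (alkylation, anti) and, with the axial C4 methyl, C6. C7 follows from the intramolecular aldol, C3 from axial vinyl addition, C10 and the C8=C9 geometry from the oxy-Cope. C6 is carried as its epimer (equatorial, keeps the reactive chair) and inverted at the end.

Key step: step 18

Remark: target numbering is used for all intermediates; "top" is the face of the six-membered ring that carries the C4 oxygen, "bottom" the face of the original diol oxygens.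
Remark: the C3 hemiketals 26–28 (and F1, F2, F5, F6) should equilibrate at C3, so their SMILES carry no descriptor there.
Remark: C11 in 16 and 17 is drawn as expected for exo-face attack; this centre is lost in step 14.

**Route**

Step 1
Reactants: 1 toluene
Product: 2 (1S,2R)-3-methylcyclohexa-3,5-diene-1,2-diol
Conditions: E. coli JM109(pDTG601A) whole cells (toluene dioxygenase), O2, glucose, phosphate buffer, 35 °C
Reagents that add atoms: dioxygen, O=O
Why: Enzymatic arene cis-dihydroxylation should give the (1S,2R)-cis-diol and so fix the absolute configuration from which every later centre is derived.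

Step 2
Reactants: 2 (1S,2R)-3-methylcyclohexa-3,5-diene-1,2-diol
Product: 3 diene acetonide
Conditions: 2,2-dimethoxypropane, TsOH (cat.), CH2Cl2, 0 °C; used at once
Reagents that add atoms: 2,2-dimethoxypropane, COC(C)(C)OC
Why: Acid-catalysed acetal exchange ties the cis-diol into a dioxolane that shields the bottom face of the diene, which is used directly because it dimerises on standing.

Step 3
Reactants: 3 diene acetonide
Product: 4 C4,C7-endoperoxide
Conditions: O2, tetraphenylporphyrin (cat.), hν, CH2Cl2, −78 °C
Reagents that add atoms: dioxygen, O=O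
Why: Singlet-oxygen [4+2] cycloaddition across C4/C7 should occur anti to the acetonide, which sets C4 with its oxygen on the top face.

Step 4
Reactants: 4 C4,C7-endoperoxide
Product: 5 C4-hydroxy C7-enone
Conditions: Et3N, CH2Cl2, 0 °C
Reagents that add atoms: none
Why: Kornblum–DeLaMare rearrangement removes the only α-peroxy hydrogen (C7–H), giving the C7 ketone and the tertiary C4 alcohol without touching the C4 centre.

Step 5
Reactants: 5 C4-hydroxy C7-enone
Product: 6 C4-OTBS enone
Conditions: TBSOTf, 2,6-lutidine, CH2Cl2, 0 °C
Reagents that add atoms: tert-butyldimethylsilyl trifluoromethanesulfonate, CC(C)(C)[Si](C)(C)OS(=O)(=O)C(F)(F)F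
Why: O-Silylation of the tertiary alcohol with a silyl triflate gives an ether that must last until step 20 and later sits equatorial in the reactive chair.

Step 6
Reactants: 6 C4-OTBS enone; 7 allyl bromide
Product: 8 C8-allyl enone
Conditions: LiN(iPr)2, THF, −78 °C; then 7, DMPU, −78 → −40 °C
Reagents that add atoms: none
Why: α′-Alkylation of the cross-conjugated lithium dienolate: the dioxolane keeps C8–O on the bottom face, so the allyl group must enter from the top, and the ring holds C3–O near the enolate plane, which slows β-elimination.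

Step 7
Reactants: 8 C8-allyl enone
Product: 10 C6-hydroxy C7-ketone, via lithium enolate 9 (not isolated)
Conditions: LiBH(sBu)3, THF, −78 °C; then 2-(phenylsulfonyl)-3-phenyloxaziridine, −78 °C; aqueous work-up
Reagents that add atoms: 2-(phenylsulfonyl)-3-phenyloxaziridine, O=S(=O)(N1OC1c1ccccc1)c1ccccc1
Why: Conjugate reduction gives the C6=C7 enolate regiospecifically, and enolate hydroxylation by the N-sulfonyloxaziridine should occur anti to the acetonide and the axial C4 methyl, placing C6–OH on the top face, which is also the equatorial, thermodynamically preferred position of this epimerisable centre.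

Step 8
Reactants: 10 C6-hydroxy C7-ketone
Product: 11 C6-OTIPS ketone
Conditions: TIPSOTf, 2,6-lutidine, CH2Cl2, 0 °C
Reagents that add atoms: triisopropylsilyl trifluoromethanesulfonate, CC(C)[Si](OS(=O)(=O)C(F)(F)F)(C(C)C)C(C)C
Why: O-Silylation with a bulky silyl triflate stops α-ketol isomerisation and gives an ether robust enough for the acidic acetonide cleavage.

Step 9
Reactants: 11 C6-OTIPS ketone
Product: 12 C3,C8-diol ketone
Conditions: CF3CO2H, H2O, CH2Cl2, 0 °C → rt
Reagents that add atoms: none
Why: Acid hydrolysis of the isopropylidene acetal frees the secondary C3 and tertiary C8 hydroxyls while the hindered silyl ethers should stay.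

Step 10
Reactants: 12 C3,C8-diol ketone
Product: 13 C3,C7-diketone C8-ol
Conditions: IBX, DMSO, rt
Reagents that add atoms: none
Why: Hypervalent-iodine oxidation of the only secondary alcohol gives the non-enolisable C3 ketone without glycol cleavage.

Step 11
Reactants: 13 C3,C7-diketone C8-ol
Product: 14 C8 acetate
Conditions: Ac2O, Et3N, DMAP (cat.), CH2Cl2, 0 °C
Reagents that add atoms: acetic anhydride, CC(=O)OC(C)=O
Why: DMAP-catalysed acylation of the one remaining hydroxyl installs the two carbons that become C11 and C12.

Step 12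
Reactants: 14 C8 acetate
Product: 15 β-hydroxy γ-lactone
Conditions: LiN(SiMe3)2, THF, −78 °C; AcOH, −78 °C
Reagents that add atoms: none
Why: Intramolecular acetate aldol addition: the enolate of the axial C8 acetate can only reach C7 from the bottom face (the same face of C3 is blocked by the axial C4 methyl), so the lactone is cis-fused and the new C7–OH lies on the top face.

Step 13
Reactants: 15 β-hydroxy γ-lactone
Product: 16 Mannich base
Conditions: LiN(iPr)2 (2.2 equiv), THF, −78 °C; then [Me2N=CH2]I, −78 → 0 °C
Reagents that add atoms: dimethylmethyleneiminium iodide, C=[N+](C)C.[I-]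
Why: Mannich reaction of the lactone enolate, formed as the dianion so that the C7 alkoxide cannot be eliminated, adds C13; the C11 centre it creates is removed in step 14.

Step 14
Reactants: 16 Mannich base
Product: 18 α-methylene β-hydroxy lactone, via trimethylammonium iodide 17 (not isolated)
Conditions: MeI, CH2Cl2, rt; then aq. NaHCO3
Reagents that add atoms: none
Why: Quaternisation followed by E1cB loss of trimethylamine (standard α-methylenation of a lactone) gives a lactone without an acidic α-hydrogen.

Step 15
Reactants: 18 α-methylene β-hydroxy lactone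
Product: 19 methyl ketone
Conditions: PdCl2 (cat.), CuCl, O2, DMF/H2O, rt
Reagents that add atoms: water, O
Why: Wacker–Tsuji oxidation converts the terminal allyl alkene into the C10 methyl ketone, the electron-poor α-methylene lactone being much less reactive towards PdCl2.

Step 16
Reactants: 19 methyl ketone
Product: 20 dihydrofuran propellane ketone
Conditions: pyridinium p-toluenesulfonate (cat.), 4 Å molecular sieves, benzene, 60 °C
Reagents that add atoms: none
Why: Acid-catalysed cyclodehydration of the γ-hydroxy ketone (C7–OH is cis to the C8 side chain) gives the endocyclic 5-methyl-2,3-dihydrofuran, that is the C9=C10 enol ether with its position and Z geometry fixed by the ring.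

Step 17
Reactants: 20 dihydrofuran propellane ketone; 21 vinylmagnesium bromide
Product: 22 C3 vinyl carbinol
Conditions: 21, CeCl3, THF, −78 °C
Reagents that add atoms: none
Why: 1,2-Addition of the organocerium reagent to the non-enolisable C3 ketone should occur axially from the top face, because the bottom face is blocked by the axial C8–O1 and C4–CH3 bonds, giving the axial vinyl group cis to C9 and sparing the lactone.

Step 18
Reactants: 22 C3 vinyl carbinol
Product: 24 ring-expanded ketone, via potassium enolate 23 (not isolated)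
Conditions: KN(SiMe3)2, 18-crown-6, THF, −78 → 0 °C; AcOH, −78 °C
Reagents that add atoms: none
Why: The C3 potassium alkoxide undergoes a concerted [3,3] shift through a chair-like array C1=C2–C3–C8–C9=C10 (anionic oxy-Cope rearrangement), in which C1–C10 forms and C3–C8 breaks, and the enolate is protonated to the C3 ketone. The closest known reaction type is the anionic oxy-Cope ring expansion of cis-1-vinyl-2-alkenylcyclohexanols to cyclodec-5-enones, here with a cyclic enol ether as the second alkene. The ten-membered carbocycle arises by four-atom ring expansion of the cyclohexane (sigmatropic, not an end-to-end cyclisation) and stays bridged by the C7–O–C10 oxygen. C10 is set because C1 can only bond to the face of the dihydrofuran C9=C10 bond on which C3 lies (suprafacial across C8–C9–C10), so the C8 configuration is relayed to C10. The step needs the C8=C9 isomer with C7 and C10 cis: this is secured because the new double bond is endocyclic in the five-membered C7–C8=C9–C10–O ring, and only the chair with axial vinyl, axial O1 and equatorial C9 brings C1 within reach of C10, the chair that the equatorial C4 and C6 silyloxy groups enforce. The lactone has no α-hydrogen, and the main competitor, Grob-type loss of the C7 oxygen, is countered by low temperature and a cold quench.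

Step 19
Reactants: 24 ring-expanded ketone
Product: 26 hemiketal acetate, via open hydroxy ketone 25 (not isolated)
Conditions: CsOAc, AcOH, DABCO (cat.), DMF, 40 °C
Reagents that add atoms: acetic acid (delivered as caesium acetate), CC(=O)O
Why: Proposed new method: acetate (or DABCO, then acetate) adds to C13 of the α-methylene lactone, the ester enolate expels the C7 alkoxide (E1cB) with relief of the strained bicyclic enol lactone and gain of the C7=C11–C8=C9 conjugation, and the freed C10 alkoxide closes on the C3 ketone; the closest known reaction type is the amine- or carboxylate-mediated SN2′ transposition of Morita–Baylis–Hillman acetates and addition–elimination on 2-(alkoxymethyl)acrylates.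

Step 20
Reactants: 26 hemiketal acetate
Product: 27 desilylated hemiketal
Conditions: HF·pyridine, pyridine, THF, 0 °C → rt
Reagents that add atoms: none
Why: Fluoride-mediated cleavage of both silyl ethers under buffered conditions should leave acetate, butenolide and hemiketal intact.

Step 21
Reactants: 27 desilylated hemiketal
Product: 28 C6 acetate hemiketal
Conditions: PPh3, diisopropyl azodicarboxylate, AcOH, toluene, 0 °C → rt
Reagents that add atoms: acetic acid, CC(=O)O
Why: Mitsunobu reaction: SN2 displacement of the activated allylic C6 alcohol by acetate inverts C6 to the configuration of the target, the tertiary hydroxyls being inert.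

Step 22
Reactants: 28 C6 acetate hemiketal
Product: 29 CNP0144020.1
Conditions: MsCl, Et3N, CH2Cl2, −20 → 0 °C
Reagents that add atoms: none
Why: Hemiketal dehydration: sulfonylation of the hemiketal hydroxyl and loss of the only available β-hydrogen (C2–H) from the oxocarbenium ion gives the cyclic enol ether under basic conditions that protect the acid-sensitive product.

**Compound list**

1 | toluene | Cc1ccccc1 | starting material
2 | (1S,2R)-3-methylcyclohexa-3,5-diene-1,2-diol (C8–OH and C3–OH cis, bottom face) | CC1=CC=C[C@H](O)[C@@H]1O | intermediate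
3 | (3aR,7aS)-2,2,4-trimethyl-3a,7a-dihydro-1,3-benzodioxole (acetonide of 2) | CC1=CC=C[C@H]2[C@@H]1OC(C)(C)O2 | intermediate
4 | endoperoxide: C4–O–O–C7 bridge on the top face, C5=C6, C3/C8 acetonide on the bottom face | C[C@@]12C=C[C@@H](OO1)[C@@H]1OC(C)(C)O[C@H]21 | intermediate
5 | hydroxy enone: C7 ketone, C5=C6, tertiary C4–OH (top), C3/C8 acetonide (bottom) | C[C@]1(O)C=CC(=O)[C@@H]2OC(C)(C)O[C@H]12 | intermediate
6 | C4 tert-butyldimethylsilyl ether of 5 | C[C@]1(O[Si](C)(C)C(C)(C)C)C=CC(=O)[C@@H]2OC(C)(C)O[C@H]12 | intermediate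
7 | allyl bromide (3-bromoprop-1-ene) | C=CCBr | starting material
8 | C8-allyl enone: allyl on the top face of C8, C8–O still in the acetonide | C[C@]1(O[Si](C)(C)C(C)(C)C)C=CC(=O)[C@]2(CC=C)OC(C)(C)O[C@H]12 | intermediate
9 | lithium C6=C7 enolate of the 5,6-dihydro ketone | C[C@]1(O[Si](C)(C)C(C)(C)C)CC=C([O-])[C@]2(CC=C)OC(C)(C)O[C@H]12.[Li+] | intermediate (not isolated)
10 | C6-hydroxy C7-ketone: C6–OH on the top face, cis to C4–OTBS | C[C@]1(O[Si](C)(C)C(C)(C)C)C[C@@H](O)C(=O)[C@]2(CC=C)OC(C)(C)O[C@H]12 | intermediate
11 | C6 triisopropylsilyl ether of 10 | C[C@]1(O[Si](C)(C)C(C)(C)C)C[C@@H](O[Si](C(C)C)(C(C)C)C(C)C)C(=O)[C@]2(CC=C)OC(C)(C)O[C@H]12 | intermediate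
12 | keto diol: free secondary C3–OH and tertiary C8–OH, both on the bottom face | C[C@]1(O[Si](C)(C)C(C)(C)C)C[C@@H](O[Si](C(C)C)(C(C)C)C(C)C)C(=O)[C@@](O)(CC=C)[C@@H]1O | intermediate
13 | C3,C7-diketone with free tertiary C8–OH | C[C@]1(O[Si](C)(C)C(C)(C)C)C[C@@H](O[Si](C(C)C)(C(C)C)C(C)C)C(=O)[C@@](O)(CC=C)C1=O | intermediate
14 | C8 acetate of 13 | C[C@]1(O[Si](C)(C)C(C)(C)C)C[C@@H](O[Si](C(C)C)(C(C)C)C(C)C)C(=O)[C@@](OC(C)=O)(CC=C)C1=O | intermediate
15 | cis-fused β-hydroxy γ-lactone O1–C12(=O)–C11H2–C7, C7–OH on the top face, C3 ketone | C[C@]1(O[Si](C)(C)C(C)(C)C)C[C@@H](O[Si](C(C)C)(C(C)C)C(C)C)[C@]2(O)CC(=O)O[C@]2(CC=C)C1=O | intermediate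
16 | C11-(dimethylaminomethyl) lactone (Mannich base) | C[C@]1(O[Si](C)(C)C(C)(C)C)C[C@@H](O[Si](C(C)C)(C(C)C)C(C)C)[C@]2(O)[C@@H](CN(C)C)C(=O)O[C@]2(CC=C)C1=O | intermediate
17 | C11-(trimethylammoniomethyl) lactone iodide | C[C@]1(O[Si](C)(C)C(C)(C)C)C[C@@H](O[Si](C(C)C)(C(C)C)C(C)C)[C@]2(O)[C@@H](C[N+](C)(C)C)C(=O)O[C@]2(CC=C)C1=O.[I-] | intermediate (not isolated)
18 | α-methylene β-hydroxy γ-lactone (C11=C13H2) with C8 allyl | C[C@]1(O[Si](C)(C)C(C)(C)C)C[C@@H](O[Si](C(C)C)(C(C)C)C(C)C)[C@]2(O)C(=C)C(=O)O[C@]2(CC=C)C1=O | intermediate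
19 | methyl ketone C8–C9H2–C10(=O)–CH3 (in equilibrium with its C7–O–C10 hemiketal) | C[C@]1(O[Si](C)(C)C(C)(C)C)C[C@@H](O[Si](C(C)C)(C(C)C)C(C)C)[C@]2(O)C(=C)C(=O)O[C@]2(CC(C)=O)C1=O | intermediate
20 | propellane ketone: 5-methyl-2,3-dihydrofuran C7–O–C10(CH3)=C9H–C8 and α-methylene γ-lactone both fused on C7–C8, C3 ketone | C[C@]1(O[Si](C)(C)C(C)(C)C)C[C@@H](O[Si](C(C)C)(C(C)C)C(C)C)[C@@]23OC(C)=C[C@@]2(OC(=O)C3=C)C1=O | intermediate
21 | vinylmagnesium bromide | C=C[Mg]Br | starting material
22 | oxy-Cope precursor: 20 with C3 tertiary alcohol (bottom) and C3 vinyl on the top face, cis to C9 | C[C@]1(O[Si](C)(C)C(C)(C)C)C[C@@H](O[Si](C(C)C)(C(C)C)C(C)C)[C@@]23OC(C)=C[C@@]2(OC(=O)C3=C)[C@@]1(O)C=C | intermediate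
23 | potassium C2=C3 enolate of 24 | C[C@]1(O[Si](C)(C)C(C)(C)C)C[C@@H](O[Si](C(C)C)(C(C)C)C(C)C)[C@@]23O[C@@](C)(C/C=C1\[O-])C=C2OC(=O)C3=C.[K+] | intermediate (not isolated)
24 | oxy-Cope product: ten-membered C3 ketone, C8=C9 inside the C7–O–C10 2,5-dihydrofuran bridge, α-methylene lactone, C10 (S) | C[C@]1(O[Si](C)(C)C(C)(C)C)C[C@@H](O[Si](C(C)C)(C(C)C)C(C)C)[C@@]23O[C@@](C)(CCC1=O)C=C2OC(=O)C3=C | intermediate
25 | open C10-hydroxy C3-ketone: butenolide C7=C11 with C13–OAc and (E)-C8=C9 | CC(=O)OCC1=C2/C(=C\[C@@](C)(O)CCC(=O)[C@@](C)(O[Si](C)(C)C(C)(C)C)C[C@H]2O[Si](C(C)C)(C(C)C)C(C)C)OC1=O | intermediate (not isolated)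
26 | C3 hemiketal of 25 (C3–O–C10 bridge), C4–OTBS, C6–OTIPS | CC(=O)OCC1=C2/C(=C\[C@]3(C)CCC(O)(O3)[C@@](C)(O[Si](C)(C)C(C)(C)C)C[C@H]2O[Si](C(C)C)(C(C)C)C(C)C)OC1=O | intermediate
27 | hemiketal with free C4–OH and C6–OH (C6–OH on the top face) | CC(=O)OCC1=C2/C(=C\[C@]3(C)CCC(O)(O3)[C@@](C)(O)C[C@H]2O)OC1=O | intermediate
28 | hemiketal diacetate with inverted C6 | CC(=O)OCC1=C2/C(=C\[C@]3(C)CCC(O)(O3)[C@@](C)(O)C[C@@H]2OC(C)=O)OC1=O | intermediate
29 | CNP0144020.1 | CC(=O)OCC1=C2/C(=C\[C@]3(C)CC=C(O3)[C@@](C)(O)C[C@@H]2OC(C)=O)OC1=O | target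

**Step count and risks**

Total: 22 steps. Longest linear sequence: 22 steps (fully linear from toluene 1).

Steps most likely to fail:

1. Step 19 (proposed new method). Acetate may add to C13 too slowly or reversibly, so that the lactone enolate is reprotonated instead of expelling the C7 alkoxide, or the bridge may open at C10–O in the buffered medium. The fallback is a sulfur relay with known chemistry. Starting from 24, thiophenol with Et3N and then DBU should add to C13 (thia-Michael addition) and expel the C7 alkoxide (β-alkoxide elimination from the ester enolate), giving after hemiketal closure the allyl phenyl sulfide F1. S-Methylation with MeOTf gives the allylic sulfonium triflate F2, whose primary allylic carbon is displaced by CsOAc in DMF, which returns the route to 26.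

2. Step 18 (key step). The alkoxide may fragment instead of rearranging: Grob-type cleavage of C3–C8 with loss of the C7 enol-ether oxygen. The alkoxide or the product enolate may also add to the α-methylene lactone. The fallback keeps the same bond changes but avoids any anion. Compound 22 is silylated with N-(trimethylsilyl)imidazole to the trimethylsilyl ether F3, which is heated (toluene, sealed tube, 160–180 °C) so that the neutral oxy-Cope rearrangement runs through the same chair to the trimethylsilyl enol ether F4. Mild hydrolysis (AcOH, H2O, THF) then gives 24.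

3. Step 21. The activated allylic alcohol may eliminate to the C5=C6 diene or be displaced with incomplete inversion. The fallback replaces displacement by oxidation and directed reduction. From 27, MnO2 should oxidise only the allylic C6 alcohol to the enone F5. Reduction with Me4NBH(OAc)3, delivered intramolecularly from the C4 hydroxyl (1,3-anti hydroxyl-directed reduction), should give the alcohol F6 with the C6 configuration of the target. Ac2O in pyridine acetylates its only secondary hydroxyl and rejoins the route at 28.

Further compounds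
F1 | step 19 | allyl phenyl sulfide: 26 with SPh in place of OAc at C13 | c1ccccc1SCC1=C2/C(=C\[C@]3(C)CCC(O)(O3)[C@@](C)(O[Si](C)(C)C(C)(C)C)C[C@H]2O[Si](C(C)C)(C(C)C)C(C)C)OC1=O
F2 | step 19 | S-methyl-S-phenyl allylic sulfonium triflate of F1 | C[S+](c1ccccc1)CC1=C2/C(=C\[C@]3(C)CCC(O)(O3)[C@@](C)(O[Si](C)(C)C(C)(C)C)C[C@H]2O[Si](C(C)C)(C(C)C)C(C)C)OC1=O.[O-]S(=O)(=O)C(F)(F)F
F3 | step 18 | C3 trimethylsilyl ether of 22 | C[C@]1(O[Si](C)(C)C(C)(C)C)C[C@@H](O[Si](C(C)C)(C(C)C)C(C)C)[C@@]23OC(C)=C[C@@]2(OC(=O)C3=C)[C@@]1(O[Si](C)(C)C)C=C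
F4 | step 18 | C2=C3 trimethylsilyl enol ether of 24 | C[C@]1(O[Si](C)(C)C(C)(C)C)C[C@@H](O[Si](C(C)C)(C(C)C)C(C)C)[C@@]23O[C@@](C)(C/C=C1\O[Si](C)(C)C)C=C2OC(=O)C3=C
F5 | step 21 | C6 ketone (enone) of 27 | CC(=O)OCC1=C2/C(=C\[C@]3(C)CCC(O)(O3)[C@@](C)(O)CC2=O)OC1=O
F6 | step 21 | C6 epimer of 27 (C6–OH on the bottom face) | CC(=O)OCC1=C2/C(=C\[C@]3(C)CCC(O)(O3)[C@@](C)(O)C[C@@H]2O)OC1=O
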